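**Assumption:** the target SMILES has no stereocentres (C28H22O5), so no enantiomer needs to be set; the macrocycle is treated as conformationally mobile.

## Retrosynthetic overview
1. The 18-membered macrocycle is closed last, at the quinone C3–CH2 bond. A primary alkyl radical from ArCH2CH2CO2H adds to a 2-aryloxy-1,4-benzoquinone in a decarboxylative macrocyclisation.
2. The 2-aryloxyquinone comes from Fremy oxidation of a 3-aryloxyphenol, which is a resorcinol mono-aryl ether.
3. The seco-acid is built from two Heck couplings, an aryl iodide with a vinyl diaryl ether and then an aryl bromide with acrylic acid. One hydrogenation then gives both CH2CH2 units.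
4. Both diaryl ethers come from Cu-catalysed Ullmann coupling of a bromo-iodobenzene with excess catechol or resorcinol. Ring B is iodinated para to its free OH.
5. Rings A, B, C and the quinone ring all exist before the macrocycle closes. The quinone is formed one step before ring closure.

## Route

**Step 1**
Reactants: 1 catechol (Oc1ccccc1O, 4 equiv); 2 1-bromo-4-iodobenzene (Brc1ccc(I)cc1)
Product: 3 2-(4-bromophenoxy)phenol
Conditions: CuI (10 mol%), picolinic acid (20 mol%), K3PO4, DMSO, 80 °C, N2
Reagents that add atoms: none
Why: Ullmann-type C–O coupling is selective for C–I over C–Br, and excess catechol gives the mono-aryl ether; no stereocentre is formed.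

**Step 2**
Reactants: 3 2-(4-bromophenoxy)phenol
Product: 4 2-(4-bromophenoxy)-4-iodophenol
Conditions: NIS, MeCN, 0 °C → rt
Reagents that add atoms: N-iodosuccinimide, O=C1CCC(=O)N1I (adds I)
Why: electrophilic aromatic iodination occurs para to the free OH, the position that later carries the ring B CH2CH2 bridge, while the bromophenoxy ring is less activated.

**Step 3**
Reactants: 5 resorcinol (Oc1cccc(O)c1, 4 equiv); 6 1-bromo-3-iodobenzene (Brc1cccc(I)c1)
Product: 7 3-(3-bromophenoxy)phenol
Conditions: CuI (10 mol%), picolinic acid (20 mol%), K3PO4, DMSO, 80 °C, N2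
Reagents that add atoms: none
Why: the same chemoselective Ullmann coupling (C–I over C–Br) installs the ring C–O–(future quinone ring) ether.

**Step 4**
Reactants: 7 3-(3-bromophenoxy)phenol; 8 potassium vinyltrifluoroborate (C=C[B-](F)(F)F.[K+])
Product: 9 3-(3-ethenylphenoxy)phenol
Conditions: PdCl2(dppf) (5 mol%), Cs2CO3, THF/H2O 9:1, 80 °C
Reagents that add atoms: none (the vinyl group comes from reactant 8)
Why: Suzuki–Miyaura vinylation of the aryl bromide tolerates the free phenol and gives the styrene partner for the bibenzyl bridge.

**Step 5**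
Reactants: 4 2-(4-bromophenoxy)-4-iodophenol; 9 3-(3-ethenylphenoxy)phenol
Product: 10 2-(4-bromophenoxy)-4-[(E)-2-[3-(3-hydroxyphenoxy)phenyl]ethenyl]phenol
Conditions: Pd(OAc)2 (5 mol%), NaHCO3, nBu4NBr, DMF, 70 °C
Reagents that add atoms: none
Why: Mizoroki–Heck coupling occurs at the much more reactive Ar–I and leaves the Ar–Br untouched at this temperature; the E/Z geometry of the stilbene is irrelevant because it is hydrogenated later.

**Step 6**
Reactants: 10 stilbene aryl bromide; 11 acrylic acid (C=CC(=O)O)
Product: 12 (E)-3-[4-[2-hydroxy-5-[(E)-2-[3-(3-hydroxyphenoxy)phenyl]ethenyl]phenoxy]phenyl]prop-2-enoic acid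
Conditions: Pd(OAc)2 (5 mol%), P(o-tol)3, Et3N, DMF, 110 °C
Reagents that add atoms: none (the acrylic acid carbons come from reactant 11)
Why: a second Mizoroki–Heck reaction at the Ar–Br builds the three-carbon acid chain, whose CO2H is later lost in the radical step.

**Step 7**
Reactants: 12 cinnamic acid/stilbene
Product: 13 3-[4-[2-hydroxy-5-[2-[3-(3-hydroxyphenoxy)phenyl]ethyl]phenoxy]phenyl]propanoic acid
Conditions: H2 (1 atm), 10% Pd/C, EtOH/EtOAc, rt
Reagents that add atoms: none (H2 only)
Why: catalytic hydrogenation saturates the stilbene and the cinnamic acid together, no halogen is left to hydrogenolyse, the diaryl ethers are inert, and no stereocentre is formed.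

**Step 8**
Reactants: 13 saturated phenol acid
Product: 14 3-[4-[2-hydroxy-5-[2-[3-[(3,6-dioxocyclohexa-1,4-dien-1-yl)oxy]phenyl]ethyl]phenoxy]phenyl]propanoic acid (2-aryloxy-1,4-benzoquinone seco-acid)
Conditions: Fremy's salt (2.2 equiv), KH2PO4 buffer, acetone/H2O, rt
Reagents that add atoms: water, O (its oxygen becomes the new C=O); Fremy's salt, [K+].[K+].[O-]S(=O)(=O)N([O])S(=O)(=O)[O-] (oxidant, no atoms retained)
Why: Teuber oxidation converts a phenol with a free para position into the p-quinone, so the 3-aryloxyphenol gives the 2-aryloxybenzoquinone with its C3–H as the acceptor site, while ring B's phenol (para position blocked by the alkyl chain) reacts much more slowly.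

**Step 9**
Reactants: 14 quinone seco-acid
Product: 15 marchantinquinone
Conditions: AgNO3 (0.3 equiv), (NH4)2S2O8 (3 equiv), MeCN/H2O 1:1, 70 °C; 14 added by syringe pump over 6 h (about 1 mM final)
Reagents that add atoms: none (persulfate, [NH4+].[NH4+].[O-]S(=O)(=O)OOS(=O)(=O)[O-], is only the oxidant; CO2 is lost)
Why: Proposed new method: Ag(II)/SO4•− oxidises the carboxylate and CO2 is lost to give the nucleophilic primary radical ArCH2CH2•, which adds to the electron-poor quinone C=C at C3 next to the aryloxy group (an 18-membered closure) to give a captodative radical stabilised by OAr and the C1 carbonyl, and excess persulfate re-oxidises the resulting hydroquinone to the quinone; the closest known reaction is the intermolecular Ag/persulfate decarboxylative alkylation of quinones (Minisci/Fontana type), and slow addition at about 1 mM favours ring closure over oligomerisation; no stereocentre forms.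

## Compound list
1 | catechol | Oc1ccccc1O | starting material
2 | 1-bromo-4-iodobenzene | Brc1ccc(I)cc1 | starting material
3 | 2-(4-bromophenoxy)phenol | Oc1ccccc1Oc1ccc(Br)cc1 | intermediate
4 | 2-(4-bromophenoxy)-4-iodophenol | Oc1ccc(I)cc1Oc1ccc(Br)cc1 | intermediate
5 | resorcinol | Oc1cccc(O)c1 | starting material
6 | 1-bromo-3-iodobenzene | Brc1cccc(I)c1 | starting material
7 | 3-(3-bromophenoxy)phenol | Oc1cccc(Oc2cccc(Br)c2)c1 | intermediate
8 | potassium vinyltrifluoroborate | C=C[B-](F)(F)F.[K+] | starting material
9 | 3-(3-ethenylphenoxy)phenol | C=Cc1cccc(Oc2cccc(O)c2)c1 | intermediate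
10 | 2-(4-bromophenoxy)-4-[(E)-2-[3-(3-hydroxyphenoxy)phenyl]ethenyl]phenol | Oc1ccc(/C=C/c2cccc(Oc3cccc(O)c3)c2)cc1Oc1ccc(Br)cc1 | intermediate
11 | acrylic acid | C=CC(=O)O | starting material
12 | (E)-cinnamic acid/stilbene | OC(=O)/C=C/c1ccc(Oc2cc(/C=C/c3cccc(Oc4cccc(O)c4)c3)ccc2O)cc1 | intermediate
13 | saturated phenol acid | OC(=O)CCc1ccc(Oc2cc(CCc3cccc(Oc4cccc(O)c4)c3)ccc2O)cc1 | intermediate
14 | quinone seco-acid | OC(=O)CCc1ccc(Oc2cc(CCc3cccc(OC4=CC(=O)C=CC4=O)c3)ccc2O)cc1 | intermediate
15 | marchantinquinone | O=C1C=CC(=O)C2=C1CCc1ccc(cc1)Oc1cc(ccc1O)CCc1cccc(c1)O2 | target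

## Totals
Total steps: 9. Longest linear sequence: 7 steps (steps 1 → 2 → 5 → 6 → 7 → 8 → 9). The branch of steps 3 → 4 is equally long before it joins at step 5.

## Three steps most likely to fail
1. **Step 9, radical macrocyclisation.** The radical could add at C5/C6 of the quinone instead of C3, and the free ring B phenol could be oxidised by persulfate or oligomers could form.
   - Fallback: change the ring-closing bond. Build the 2-aryloxy-1,4-dimethoxybenzene analogue with a C3 bromide and an ArCH=CH2 arm, close the ring by intramolecular Heck, hydrogenate, and unmask the quinone with CAN or AgO/HNO3 as the last step.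
2. **Step 8, Fremy oxidation.** The ring B phenol or the acid may interfere, giving an o-quinone or a low yield.
   - Fallback: protect ring B's OH as its TBS ether before the oxidation (TBSCl, imidazole). Oxidise the single free phenol, run step 9, then remove the silyl group with HF·pyridine.
3. **Step 1, catechol mono-arylation.** Copper can oxidise catechol, and bis-arylation is possible.
   - Fallback: metal-free O-arylation of mono-TBS-catechol with a (4-bromophenyl)(mesityl)iodonium salt, then TBAF removal of the silyl group.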